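**Retrosynthetic overview**

1. The target is taken back to its tris(methoxymethyl) ether; the three acetals are removed last, under acid, which cannot open ring C.
2. Ring C is cut at C3–C4 to give an achiral 2-[(1-arylethenyl)oxy]benzaldehyde, an isomer of the flavanone. Its formyl C–H adds across C2=C3 (enantioselective rhodium-catalysed hydroacylation), forming the C3–C4 bond, ring C, the C4 ketone and the C2 stereocentre in one operation.
3. Enabling feature: C3 is an unsubstituted CH2 between the C4 carbonyl and C2, C2 carries both O1 and ring B, and C4 and O1 are ortho on ring A. So C4(=O)–C3H2–C2H is the retron of a ring A formyl group plus a 1,1-disubstituted enol ether C2=C3H2.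
4. The enol ether comes from dehydrochlorination of a beta-chloro ether, made by Mitsunobu union of the ring A phenol (bis-MOM phloroglucinaldehyde) with a ring B chlorohydrin. The chlorohydrin comes from the ring B aldehyde (chloromethyllithium addition, Stille prenylation, regioselective methylation of 3-bromo-4,5-dihydroxybenzaldehyde).
5. Ring order: rings A and B are bought as benzenes; ring C is the only ring formed, in the key step.

Key step: step 8

Remark: the stereocentre in the SMILES is C2 with S configuration (that of natural flavanones); which enantiomer of the bisphosphine gives 2S in step 8 has to be found by experiment.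

**Step 1**
Reactants: 1 2,4,6-trihydroxybenzaldehyde
Product: 2 2-hydroxy-4,6-bis(methoxymethoxy)benzaldehyde
Conditions: MOMCl (2.1 equiv), i-Pr2NEt, CH2Cl2, 0 °C to rt
Reagents that add atoms: chloromethyl methyl ether (MOMCl), COCCl
Why: Williamson-type O-alkylation should stop at the bis-ether because the hydroxyl that is hydrogen-bonded to the formyl group is the least nucleophilic one and stays free (selective MOM protection).

**Step 2**
Reactants: 3 3-bromo-4,5-dihydroxybenzaldehyde
Product: 4 3-bromo-5-hydroxy-4-methoxybenzaldehyde
Conditions: MeI (1.05 equiv), Li2CO3, DMF, 40 °C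
Reagents that add atoms: iodomethane, CI
Why: The 4-OH, para to the formyl group and ortho to bromine, is the most acidic phenol, so the weak base Li2CO3 should form only its phenoxide, which is methylated (regioselective Williamson ether synthesis).

**Step 3**
Reactants: 4 3-bromo-5-hydroxy-4-methoxybenzaldehyde
Product: 5 3-bromo-4-methoxy-5-(methoxymethoxy)benzaldehyde
Conditions: MOMCl, i-Pr2NEt, CH2Cl2, 0 °C to rt
Reagents that add atoms: chloromethyl methyl ether (MOMCl), COCCl
Why: Williamson-type MOM protection of the remaining phenol masks the acidic OH for the organometallic steps that follow.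

**Step 4**
Reactants: 5 3-bromo-4-methoxy-5-(methoxymethoxy)benzaldehyde; 6 tributyl(3-methylbut-2-en-1-yl)stannane
Product: 7 4-methoxy-3-(methoxymethoxy)-5-(3-methylbut-2-en-1-yl)benzaldehyde
Conditions: Pd(PPh3)4, DMF, 100 °C
Reagents that add atoms: none
Why: Stille cross-coupling at zerovalent palladium should give the linear prenyl arene by reductive elimination from the less hindered primary end of the prenylpalladium species, and the allylstannane does not add to the free aldehyde without a Lewis acid.

**Step 5**
Reactants: 7 4-methoxy-3-(methoxymethoxy)-5-(3-methylbut-2-en-1-yl)benzaldehyde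
Product: 9 rac-2-chloro-1-[4-methoxy-3-(methoxymethoxy)-5-(3-methylbut-2-en-1-yl)phenyl]ethan-1-ol, via lithium alkoxide 8 (not isolated)
Conditions: ICH2Cl, MeLi·LiBr, THF, −78 °C; then AcOH, −78 °C to rt
Reagents that add atoms: chloroiodomethane, ClCI
Why: Iodine–lithium exchange makes chloromethyllithium in the presence of the aldehyde, which traps it at −78 °C, and cold protonation of the alkoxide gives the chlorohydrin before an epoxide can close (carbenoid addition to an aldehyde); the new stereocentre is racemic and is erased in step 7.

**Step 6**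
Reactants: 9 rac-2-chloro-1-[4-methoxy-3-(methoxymethoxy)-5-(3-methylbut-2-en-1-yl)phenyl]ethan-1-ol; 2 2-hydroxy-4,6-bis(methoxymethoxy)benzaldehyde
Product: 10 rac-2-{2-chloro-1-[4-methoxy-3-(methoxymethoxy)-5-(3-methylbut-2-en-1-yl)phenyl]ethoxy}-4,6-bis(methoxymethoxy)benzaldehyde
Conditions: PPh3, DIAD, THF, 0 °C to rt
Reagents that add atoms: none
Why: In this Mitsunobu etherification the acidic, chelated phenol 2 is the pronucleophile and displaces the oxyphosphonium group of the secondary benzylic alcohol; the configuration of this carbon does not matter because step 7 makes it trigonal.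

**Step 7**
Reactants: 10 rac-2-{2-chloro-1-[4-methoxy-3-(methoxymethoxy)-5-(3-methylbut-2-en-1-yl)phenyl]ethoxy}-4,6-bis(methoxymethoxy)benzaldehyde
Product: 11 2-({1-[4-methoxy-3-(methoxymethoxy)-5-(3-methylbut-2-en-1-yl)phenyl]ethenyl}oxy)-4,6-bis(methoxymethoxy)benzaldehyde
Conditions: KOtBu, THF, 0 °C to rt
Reagents that add atoms: none
Why: E2 dehydrochlorination of a beta-chloroethyl aryl ether is the classical route to aryl vinyl ethers; the only beta-hydrogen is the benzylic C–H on the oxygen-bearing carbon, so only the 1,1-disubstituted enol ether can form, and the aldehyde has no alpha-hydrogen.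

**Step 8**
Reactants: 11 2-({1-[4-methoxy-3-(methoxymethoxy)-5-(3-methylbut-2-en-1-yl)phenyl]ethenyl}oxy)-4,6-bis(methoxymethoxy)benzaldehyde
Product: 12 (2S)-2-[4-methoxy-3-(methoxymethoxy)-5-(3-methylbut-2-en-1-yl)phenyl]-5,7-bis(methoxymethoxy)-2,3-dihydro-4H-chromen-4-one
Conditions: [Rh(cod)Cl]2 (cod = 1,5-cyclooctadiene), DTBM-SEGPHOS of the appropriate hand, NaB[3,5-(CF3)2C6H3]4, dry THF, 60 °C
Reagents that add atoms: none
Why: Proposed new method: the cationic monovalent rhodium bisphosphine complex should add the formyl C–H bond of 11 oxidatively (acyl hydride of trivalent rhodium, kept beside the alkene by O1), the hydride should then go to the alkene carbon that carries O1 and ring B (future C2) while rhodium takes the unsubstituted terminus (future C3), and C–C reductive elimination from the resulting seven-membered rhodacycle should form the C3–C4 bond and return the catalyst. The closest known reaction type is the rhodium-catalysed enantioselective intramolecular hydroacylation of 1,1-disubstituted alkenes, which turns ortho-(2-substituted allyl)benzaldehydes into 3-substituted six-membered benzo-fused ketones; an aryl 1-arylvinyl ether, the oxygen analogue of that tether, has not been used as the alkene. Ring C closes in the formal 6-endo-trig mode, the acyl carbon C4 bonding to the alkene terminus C3. The only stereocentre, C2, is created when the prochiral alkene inserts into the Rh–H bond and is set by catalyst control through the axially chiral bisphosphine, whose enantiomer is chosen so that hydride reaches the face that gives 2S. The step needs endo over exo cyclisation and insertion over decarbonylation: the 1,1-disubstituted alkene secures the first (the exo path would need a tertiary alkylrhodium and a reductive elimination to a quaternary carbon of a five-membered ring), and the ortho ether oxygen O1 as a hemilabile donor on a cationic chelated rhodium centre should secure the second. The trisubstituted prenyl alkene and the acetal groups should stay untouched.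

**Step 9**
Reactants: 12 (2S)-2-[4-methoxy-3-(methoxymethoxy)-5-(3-methylbut-2-en-1-yl)phenyl]-5,7-bis(methoxymethoxy)-2,3-dihydro-4H-chromen-4-one
Product: 13 (2S)-5,7-dihydroxy-2-[3-hydroxy-4-methoxy-5-(3-methylbut-2-en-1-yl)phenyl]-2,3-dihydro-4H-chromen-4-one
Conditions: 3 M aq. HCl, MeOH, 40 °C
Reagents that add atoms: none
Why: Acid-catalysed acetal exchange with methanol should remove the three MOM groups while C2 stays configurationally stable (no base is present for a retro-oxa-Michael opening of ring C), and the prenyl group, flanked by OMe and not by a free OH, cannot cyclise to a chroman.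

**Compound list**

1 | 2,4,6-trihydroxybenzaldehyde | O=Cc1c(O)cc(O)cc1O | starting material
2 | 2-hydroxy-4,6-bis(methoxymethoxy)benzaldehyde | O=Cc1c(O)cc(OCOC)cc1OCOC | intermediate
3 | 3-bromo-4,5-dihydroxybenzaldehyde | O=Cc1cc(O)c(O)c(Br)c1 | starting material
4 | 3-bromo-5-hydroxy-4-methoxybenzaldehyde | O=Cc1cc(O)c(OC)c(Br)c1 | intermediate
5 | 3-bromo-4-methoxy-5-(methoxymethoxy)benzaldehyde | O=Cc1cc(OCOC)c(OC)c(Br)c1 | intermediate
6 | tributyl(3-methylbut-2-en-1-yl)stannane | CCCC[Sn](CCCC)(CCCC)CC=C(C)C | starting material
7 | 4-methoxy-3-(methoxymethoxy)-5-(3-methylbut-2-en-1-yl)benzaldehyde | O=Cc1cc(OCOC)c(OC)c(CC=C(C)C)c1 | intermediate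
8 | lithium 2-chloro-1-[4-methoxy-3-(methoxymethoxy)-5-(3-methylbut-2-en-1-yl)phenyl]ethan-1-olate (racemic, not isolated) | [Li+].[O-]C(CCl)c1cc(OCOC)c(OC)c(CC=C(C)C)c1 | intermediate
9 | rac-2-chloro-1-[4-methoxy-3-(methoxymethoxy)-5-(3-methylbut-2-en-1-yl)phenyl]ethan-1-ol | OC(CCl)c1cc(OCOC)c(OC)c(CC=C(C)C)c1 | intermediate
10 | rac-2-{2-chloro-1-[4-methoxy-3-(methoxymethoxy)-5-(3-methylbut-2-en-1-yl)phenyl]ethoxy}-4,6-bis(methoxymethoxy)benzaldehyde | O=Cc1c(OC(CCl)c2cc(OCOC)c(OC)c(CC=C(C)C)c2)cc(OCOC)cc1OCOC | intermediate
11 | 2-({1-[4-methoxy-3-(methoxymethoxy)-5-(3-methylbut-2-en-1-yl)phenyl]ethenyl}oxy)-4,6-bis(methoxymethoxy)benzaldehyde | O=Cc1c(OC(=C)c2cc(OCOC)c(OC)c(CC=C(C)C)c2)cc(OCOC)cc1OCOC | intermediate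
12 | (2S)-2-[4-methoxy-3-(methoxymethoxy)-5-(3-methylbut-2-en-1-yl)phenyl]-5,7-bis(methoxymethoxy)-2,3-dihydro-4H-chromen-4-one | COc1c(OCOC)cc([C@@H]2CC(=O)c3c(OCOC)cc(OCOC)cc3O2)cc1CC=C(C)C | intermediate
13 | (2S)-5,7-dihydroxy-2-[3-hydroxy-4-methoxy-5-(3-methylbut-2-en-1-yl)phenyl]-2,3-dihydro-4H-chromen-4-one | COc1c(O)cc([C@@H]2CC(=O)c3c(O)cc(O)cc3O2)cc1CC=C(C)C | target

**Step count and risks**

Total step count: 9. Longest linear sequence: 8 steps (from 3 through steps 2 to 9).

Steps most likely to fail:

1. Step 8 (Proposed new method). What may go wrong: decarbonylation of the doubly ortho-substituted acylrhodium hydride instead of alkene insertion, exo cyclisation to the five-membered ketone, or poor facial selectivity in the hydride transfer. Fallback with known chemistry, which keeps the C3–C4 ring closure but sets C2 beforehand; it sets out from 9 and comes back at 12. Racemic chlorohydrin 9 is oxidised with Dess–Martin periodinane to the alpha-chloro ketone F1. CBS reduction (BH3·SMe2, (S)-Me-CBS oxazaborolidine, THF, −20 °C) gives the (S)-chlorohydrin F2. Mitsunobu reaction of F2 with phenol 2 (PPh3, DIAD, toluene, −20 °C), with inversion, gives the (R)-chloro ether F3. F3 is cyclised by N-heterocyclic carbene catalysis (3-benzyl-5-(2-hydroxyethyl)-4-methylthiazolium chloride, DBU, catalytic NaI, 1,4-dioxane, 60 °C): the acyl anion equivalent formed from the aldehyde and the carbene displaces the primary halide, a known way from 2-(2-haloethoxy)benzaldehydes to chroman-4-ones, and gives 12 with C2 untouched.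

2. Step 6. What may go wrong: ionisation or elimination of the electron-rich benzylic oxyphosphonium ion instead of substitution, and slow reaction of the hindered, chelated phenol. Fallback that builds the enol ether by cross-coupling and bypasses steps 5 to 7; it sets out from 7 and comes back at 11. MeMgBr (THF, 0 °C) adds to aldehyde 7 to give the secondary alcohol F4. Dess–Martin oxidation gives the acetophenone F5. KN(SiMe3)2 and PhNTf2 (THF, −78 °C) give the 1-arylvinyl triflate F6. Palladium-catalysed C–O coupling of F6 with phenol 2 (Pd2(dba)3, 2-(di-tert-butylphosphino)biphenyl, K3PO4, toluene, 80 °C) gives 11.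

3. Step 4. What may go wrong: coupling through the gamma carbon of the prenyl unit (reverse prenyl group) and slow oxidative addition of the ortho-alkoxy aryl bromide. Fallback that builds the prenyl group in two stages; it sets out from 5 and comes back at 7. Stille coupling of 5 with allyltributylstannane (Pd(PPh3)4, DMF, 100 °C) gives the allyl arene F7, for which both ends of the allyl group give the same product. Cross-metathesis of F7 with excess 2-methyl-2-butene (second-generation Grubbs catalyst, CH2Cl2, 40 °C) turns the allyl into the prenyl group of 7.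

**Further compounds**

F1 | step 8 | 2-chloro-1-[4-methoxy-3-(methoxymethoxy)-5-(3-methylbut-2-en-1-yl)phenyl]ethan-1-one | O=C(CCl)c1cc(OCOC)c(OC)c(CC=C(C)C)c1
F2 | step 8 | (1S)-2-chloro-1-[4-methoxy-3-(methoxymethoxy)-5-(3-methylbut-2-en-1-yl)phenyl]ethan-1-ol | O[C@H](CCl)c1cc(OCOC)c(OC)c(CC=C(C)C)c1
F3 | step 8 | 2-{(1R)-2-chloro-1-[4-methoxy-3-(methoxymethoxy)-5-(3-methylbut-2-en-1-yl)phenyl]ethoxy}-4,6-bis(methoxymethoxy)benzaldehyde | O=Cc1c(O[C@@H](CCl)c2cc(OCOC)c(OC)c(CC=C(C)C)c2)cc(OCOC)cc1OCOC
F4 | step 6 | rac-1-[4-methoxy-3-(methoxymethoxy)-5-(3-methylbut-2-en-1-yl)phenyl]ethan-1-ol | CC(O)c1cc(OCOC)c(OC)c(CC=C(C)C)c1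
F5 | step 6 | 1-[4-methoxy-3-(methoxymethoxy)-5-(3-methylbut-2-en-1-yl)phenyl]ethan-1-one | CC(=O)c1cc(OCOC)c(OC)c(CC=C(C)C)c1
F6 | step 6 | 1-[4-methoxy-3-(methoxymethoxy)-5-(3-methylbut-2-en-1-yl)phenyl]ethenyl trifluoromethanesulfonate | C=C(OS(=O)(=O)C(F)(F)F)c1cc(OCOC)c(OC)c(CC=C(C)C)c1
F7 | step 4 | 4-methoxy-3-(methoxymethoxy)-5-(prop-2-en-1-yl)benzaldehyde | O=Cc1cc(OCOC)c(OC)c(CC=C)c1
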